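**Time of reading.** I had to say what the flask called epsilon held at 12 min, and I chose to count turnovers: how many lifetimes of loss E had lived through by then.

| flask | X | D | temperature | remark | time |
|---|---|---|---|---|---|
| epsilon | 0.20 M | 0.12 M | 90 °C | the very flask that is asked about, followed so far |  |
| zeta | 0.20 M | 0.18 M | 85 °C | run made earlier |  |
| flask | 0.20 M | 0.120 M | 90 °C |  | 12 min |

| run | time / min | E / % |
|---|---|---|
| epsilon | 2.50 | 28.3 |
| epsilon | 5.00 | 51.1 |
| epsilon | 8.00 | 45.4 |
| epsilon | 10.0 | 41.5 |
| zeta | 0.333 | 0.5 |
| zeta | 0.833 | 0.1 |
| zeta | 1.50 | 7.7 |
| zeta | 2.50 | 50.6 |

(each reading ± 0.5 percentage points)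

- E, in percent of the X first charged, at 12 min
- what to do for the largest gain in E; "none" if nothing gains more than 2 percentage points (north-east / north-west / south-east / north / none)
- E present, with what was taken out counted in, in percent of the X first charged, after north-west
- E present, with what was taken out counted in, in percent of the X first charged, after north

- north-east: at 12 min add D, 100% of the amount charged, then wait 6.0 min
- north-west: change nothing and wait 6.0 min more
- south-east: at 12 min raise the temperature by 25 K, then wait 6.0 min
- north: at 12 min take out 90% of the E then present, then wait 6.0 min

- E that was removed still counts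
- additions bring no volume worth counting

**First instants.** In the zeta run E read 0.1% at 0.833 min, then 50.6% at 2.50 min. That slow start and sudden rush looked as if E hastened its own making (autocatalysis).

**The middle.** In epsilon D was charged at less than X, which makes it the limiting reagent. Taking one D per E, the cap on E was 60.0% of the X. The reading at 2.50 min was about half of that cap, so I took that time as the midpoint of the making.

**The end.** The epsilon readings then fell from 51.1% to 41.5%, so something was taking E away. I treated the whole cap as made at the midpoint and defined the fade rate as the natural logarithm of cap over last reading, divided by the time since the midpoint: 0.0492 /min. By 12 min that counts 0.467 lifetimes, so I reckoned E at 37.6%. After waiting I reckoned 28.0%, and with the removal 36.7%. I would add D, since 40.0% of the X stood unreacted by my count.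

**The forecast.** It gave 38.2% (37% to 39.2%), 29.8% and 37.4%, each above mine, and chose north-east: “Adding D restarts formation from the leftover X”.

**The flask.** It gave 37.6%, 28.2% and 37.1%, and north-east won with a gain of 21 percentage points.

    X + D + E → 2 E (k = 2.11 /M²/s, Ea = 47.0 kJ/mol)
    X + D → E (k = 2.15 × 10⁻⁴ /M/s, Ea = 85.0 kJ/mol)
    E ⇌ L (K = 13.0, k = 8.55 × 10⁻⁴ /s, Ea = 96.0 kJ/mol, ΔH = −32.0 kJ/mol)
    (constants at 90 °C)

**What stood.** At 2.53 min E was made 20.7 times faster than it was used up, each step taken net, and 99% of the turnover up to 12 min of the path from X + D + E to 2 E was behind the flask at 6.00 min. Half of that turnover was done by 2.53 min, earlier than half of the turnover of the path from E to L, at 6.76 min. Started from the computed 37.6%, the fade rate gives 28.0% after 6.0 min more, beside the flask's 28.2%.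

**Second flask.** For a second flask with 0.50 M of X and the same D, I took the cap as 24.0% of its X and, assuming the same count of 0.467 lifetimes by 12 min, reckoned 15.0% of E. The computed second flask held 13.8% of E at that time.

The readings were generated by integration from invented constants, and the scatter is random.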